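**Plan**

- Retrosynthesis: the four benzyl ethers and the ethyl ether of ketone 30 are cleaved last, and the butyryl carbonyl is traced back to a silyl-protected carbinol. Ring A is then cut at C1–C2 and C3–C4 into cyclobutenone 17 and siloxyalkyne 21.
- Cyclobutenone 17 is cut across its four-membered ring into the ketene of the ring B acid chloride 10 and alkynyl ether 15; siloxyalkyne 21 comes from ester 18.
- Enabling feature: ring A (C1 butyryl, C2 OH, C3 prenyl, C4 OH, C5 CH2 to ring B, C6 OH) alternates three oxygens with three different carbon groups. A 2,4-disubstituted 3-alkoxycyclobutenone and a siloxyalkyne deliver exactly this pattern.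
- Forward: ring B is bought as 2,4,6-trimethoxytoluene and receives side chain, acetyl group and benzyl ethers (steps 1–8). The four-membered ring is formed in step 11 and ring A in step 13. Steps 14–17 cap the phenols, free and oxidise the carbinol, and remove every ether except the ring B methoxy group.
- Stereochemistry: the target has no stereocentre. The carbinol centre (step 9) and the cyclobutenone centre (step 11) arise without control and are erased in steps 16 and 13.

Key step: step 13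

Remark: the two methoxy groups flanking the ring B acetyl group are exchanged for benzyl ethers early (steps 5 and 6), because their cleavage needs conditions that are safe only before the prenyl group is present.

**Route**

Step 1
Reactants: 1 2,4,6-trimethoxytoluene
Product: 3 2,4,6-trimethoxy-3-methylbenzaldehyde, via aryl iminium chloride 2 (not isolated)
Conditions: POCl3, DMF, 0 °C → 60 °C; then aq. NaOAc, rt
Reagents that add atoms: N,N-dimethylformamide, CN(C)C=O; water, O
Why: Vilsmeier–Haack formylation of the electron-rich arene, whose two open ring positions are equivalent by symmetry and whose product is deactivated against a second formylation.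

Step 2
Reactants: 3 2,4,6-trimethoxy-3-methylbenzaldehyde
Product: 4 ethyl (E)-3-(2,4,6-trimethoxy-3-methylphenyl)prop-2-enoate
Conditions: (EtO)2P(O)CH2CO2Et, NaH, THF, 0 °C → rt
Reagents that add atoms: triethyl phosphonoacetate, CCOC(=O)CP(=O)(OCC)OCC
Why: Horner–Wadsworth–Emmons olefination of the aryl aldehyde with the stabilised phosphonate anion, which should give the E cinnamate.

Step 3
Reactants: 4 ethyl (E)-3-(2,4,6-trimethoxy-3-methylphenyl)prop-2-enoate
Product: 5 ethyl 3-(2,4,6-trimethoxy-3-methylphenyl)propanoate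
Conditions: H2 (1 atm), Pd/C, EtOAc, rt
Reagents that add atoms: none
Why: Heterogeneous catalytic hydrogenation saturates the conjugated alkene while arene, ester and aryl methyl ethers are inert.

Step 4
Reactants: 5 ethyl 3-(2,4,6-trimethoxy-3-methylphenyl)propanoate
Product: 6 ethyl 3-(3-acetyl-2,4,6-trimethoxy-5-methylphenyl)propanoate
Conditions: AcOH, (CF3CO)2O, CH2Cl2, 0 °C → rt
Reagents that add atoms: acetic acid, CC(=O)O
Why: Friedel–Crafts acylation by the mixed anhydride acetyl trifluoroacetate at the only unsubstituted ring carbon, which lies between two methoxy groups, and without a metal halide the methyl ethers should stay intact.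

Step 5
Reactants: 6 ethyl 3-(3-acetyl-2,4,6-trimethoxy-5-methylphenyl)propanoate
Product: 7 ethyl 3-(3-acetyl-2,4-dihydroxy-6-methoxy-5-methylphenyl)propanoate
Conditions: BCl3 (excess), CH2Cl2, −78 °C → rt; then ice water
Reagents that add atoms: none
Why: Chelation-directed ether cleavage in which boron bound to the acetyl oxygen delivers chloride to the methyl of each flanking methoxy group, whereas the methoxy group between C-methyl and side chain has no carbonyl neighbour and should be kept; the cold work-up avoids lactonisation onto the ester.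

Step 6
Reactants: 7 ethyl 3-(3-acetyl-2,4-dihydroxy-6-methoxy-5-methylphenyl)propanoate
Product: 8 ethyl 3-[3-acetyl-2,4-bis(benzyloxy)-6-methoxy-5-methylphenyl]propanoate
Conditions: BnBr, K2CO3, DMF, 60 °C
Reagents that add atoms: benzyl bromide, BrCc1ccccc1
Why: Williamson etherification of both phenols with a group that survives base, acid chloride formation, heat, fluoride and oxidation and is removable at −78 °C in the last step.

Step 7
Reactants: 8 ethyl 3-[3-acetyl-2,4-bis(benzyloxy)-6-methoxy-5-methylphenyl]propanoate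
Product: 9 3-[3-acetyl-2,4-bis(benzyloxy)-6-methoxy-5-methylphenyl]propanoic acid
Conditions: LiOH, THF/MeOH/H2O, rt; then 1 M HCl
Reagents that add atoms: lithium hydroxide, [Li+].[OH-]
Why: Ester saponification, to which the hindered aryl ketone and the aryl ethers are inert.

Step 8
Reactants: 9 3-[3-acetyl-2,4-bis(benzyloxy)-6-methoxy-5-methylphenyl]propanoic acid
Product: 10 3-[3-acetyl-2,4-bis(benzyloxy)-6-methoxy-5-methylphenyl]propanoyl chloride
Conditions: (COCl)2, DMF (cat.), CH2Cl2, 0 °C → rt; concentrate and use crude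
Reagents that add atoms: oxalyl chloride, ClC(=O)C(Cl)=O
Why: Acid chloride formation through the catalytic chloroiminium activator, leaving only volatile by-products before the ketene step.

Step 9
Reactants: 11 ethoxyacetylene; 12 butanal
Product: 14 racemic 1-ethoxyhex-1-yn-3-ol, via lithium ethoxyacetylide 13 (not isolated)
Conditions: n-BuLi, THF, −78 °C; then 12, −78 → 0 °C; then H2O
Reagents that add atoms: none
Why: 1,2-Addition of a lithium alkoxyacetylide to an aldehyde; the carbinol centre forms without control (racemate) and later becomes the butyryl carbonyl carbon.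

Step 10
Reactants: 14 racemic 1-ethoxyhex-1-yn-3-ol
Product: 15 racemic tert-butyl[(1-ethoxyhex-1-yn-3-yl)oxy]dimethylsilane
Conditions: TBSCl, imidazole, DMF, 0 °C → rt
Reagents that add atoms: tert-butyldimethylsilyl chloride, CC(C)(C)[Si](C)(C)Cl
Why: Silylation of the secondary alcohol under basic conditions, which also shields the acid-labile hydroxy alkynyl ether from Meyer–Schuster rearrangement.

Step 11
Reactants: 10 3-[3-acetyl-2,4-bis(benzyloxy)-6-methoxy-5-methylphenyl]propanoyl chloride; 15 racemic tert-butyl[(1-ethoxyhex-1-yn-3-yl)oxy]dimethylsilane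
Product: 17 4-{[3-acetyl-2,4-bis(benzyloxy)-6-methoxy-5-methylphenyl]methyl}-2-[1-(tert-butyldimethylsilyloxy)butyl]-3-ethoxycyclobut-2-en-1-one (diastereomer mixture), via aldoketene 16 (not isolated)
Conditions: Et3N, 15 (1.5 equiv), CH2Cl2, 40 °C, slow addition of 10
Reagents that add atoms: none
Why: Dehydrochlorination gives the aldoketene, which undergoes [2+2] cycloaddition with the electron-rich alkynyl ether, the ketene carbonyl carbon bonding to the oxygen-free alkyne carbon to give the 3-ethoxycyclobutenone; the new ring stereocentre forms without control and is erased in step 13.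

Step 12
Reactants: 18 ethyl 4-methylpent-3-enoate
Product: 21 5-methyl-1-(triisopropylsilyloxy)hex-4-en-1-yne, via lithium dibromoenolate 19 (not isolated), via lithium ynolate 20 (not isolated)
Conditions: CH2Br2, LiTMP (from 2,2,6,6-tetramethylpiperidine and n-BuLi), THF, −78 °C; then n-BuLi, −78 → 0 °C; then TIPSCl, −78 °C → rt
Reagents that add atoms: dibromomethane, BrCBr; triisopropylsilyl chloride, CC(C)[Si](Cl)(C(C)C)C(C)C
Why: Kowalski ynolate formation, in which LiCHBr2 adds to the ester, bromine–lithium exchange on the dibromoenolate triggers a 1,2-shift of the prenyl group to the ynolate, and the bulky silyl chloride silylates on oxygen.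

Step 13
Reactants: 17 4-{[3-acetyl-2,4-bis(benzyloxy)-6-methoxy-5-methylphenyl]methyl}-2-[1-(tert-butyldimethylsilyloxy)butyl]-3-ethoxycyclobut-2-en-1-one; 21 5-methyl-1-(triisopropylsilyloxy)hex-4-en-1-yne
Product: 26 racemic 1-[2,6-bis(benzyloxy)-3-({3-[1-(tert-butyldimethylsilyloxy)butyl]-2-ethoxy-6-hydroxy-5-(3-methylbut-2-enyl)-4-(triisopropylsilyloxy)phenyl}methyl)-4-methoxy-5-methylphenyl]ethanone, via vinylketene 22 (not isolated), via 4-alkenylcyclobutenone 23 (not isolated), via dienylketene 24 (not isolated), via cyclohexadienone 25 (not isolated)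
Conditions: 21 (1.5 equiv), PhMe, 120 °C, sealed tube, Ar
Reagents that add atoms: none
Why: Proposed new method: heating opens cyclobutenone 17 by 4π electrocyclic cleavage of its C1–C4 bond to vinylketene 22, whose ketene carbon is attacked by the nucleophilic, prenyl-bearing carbon of siloxyalkyne 21 in a [2+2] cycloaddition to 23, which reopens to dienylketene 24. The closest known reaction type is the Danheiser benzannulation of alkyl- and aryl-substituted cyclobutenones with siloxyalkynes to resorcinol monosilyl ethers; a 2,4-disubstituted 3-alkoxycyclobutenone leading to a hexasubstituted phloroglucinol derivative is the extension proposed here. Ring A closes by thermal disrotatory 6π electrocyclisation of 24 (bond C4–C5 of ring A, six-membered carbocycle), and cyclohexadienone 25 tautomerises to the phenol through the hydrogen on the former cyclobutenone C4. The net result is formation of the ring A bonds C1–C2 and C3–C4, so that the former carbonyl oxygen, the silyloxy group and the ethoxy group become mutually meta, with prenyl, the silyloxybutyl group and the ring B benzyl group between them. No new stereocentre is formed, the ring stereocentre of 17 is erased and the carbinol centre is carried as the racemate. The one selectivity needed, the orientation of ketene and alkyne, is secured by the polarisation of the siloxyalkyne (oxygen-free carbon nucleophilic), and reversible ring opening of 23 should funnel both alkene geometries of 24 to the arene.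

Step 14
Reactants: 26 racemic phenol from step 13
Product: 28 racemic 1-[2,6-bis(benzyloxy)-3-({2,4-bis(benzyloxy)-5-[1-(tert-butyldimethylsilyloxy)butyl]-6-ethoxy-3-(3-methylbut-2-enyl)phenyl}methyl)-4-methoxy-5-methylphenyl]ethanone, via caesium diphenolate 27 (not isolated)
Conditions: BnBr, CsF, Cs2CO3, DMF, rt → 40 °C
Reagents that add atoms: benzyl bromide, BrCc1ccccc1
Why: One-pot fluoride desilylation and Williamson etherification, in which the aryl silyl ether is cleaved far faster than the hindered secondary alkyl silyl ether and both phenoxides are capped at once by the benzyl bromide present.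

Step 15
Reactants: 28 racemic tetrabenzyl silyl ether from step 14
Product: 29 racemic 1-[2,6-bis(benzyloxy)-3-({2,4-bis(benzyloxy)-6-ethoxy-5-(1-hydroxybutyl)-3-(3-methylbut-2-enyl)phenyl}methyl)-4-methoxy-5-methylphenyl]ethanone
Conditions: TBAF, THF, rt → 45 °C
Reagents that add atoms: none
Why: Fluoride cleavage of the alkyl silyl ether; with all three ring A oxygens held as ethers and under basic conditions, the electron-rich benzylic carbinol is released without ionising to a quinone methide.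

Step 16
Reactants: 29 racemic carbinol from step 15
Product: 30 1-[5-{[3-acetyl-2,4-bis(benzyloxy)-6-methoxy-5-methylphenyl]methyl}-2,4-bis(benzyloxy)-6-ethoxy-3-(3-methylbut-2-enyl)phenyl]butan-1-one
Conditions: DMP, NaHCO3, CH2Cl2, 0 °C → rt
Reagents that add atoms: none
Why: Dess–Martin oxidation of the secondary benzylic alcohol to the aryl ketone under buffered, non-acidic conditions that leave the prenyl alkene and the fully substituted arenes alone; the last stereocentre disappears.

Step 17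
Reactants: 30 ketone from step 16
Product: 31 1-[3-[(3-acetyl-2,4-dihydroxy-6-methoxy-5-methylphenyl)methyl]-2,4,6-trihydroxy-5-(3-methylbut-2-enyl)phenyl]butan-1-one (CNP0109173.0)
Conditions: BCl3, C6HMe5, CH2Cl2, −78 → −30 °C; then MeOH
Reagents that add atoms: none
Why: Lewis acid ether cleavage in which BCl3 with pentamethylbenzene as a non-basic benzyl cation scavenger removes the four benzyl ethers and, assisted by chelation to the butyryl carbonyl, the ethyl ether at low temperature, while the ring B methoxy group without carbonyl neighbour should be kept.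

**Compound list**

1 | 2,4,6-trimethoxytoluene | COc1cc(OC)c(C)c(OC)c1 | starting material
2 | N-[(2,4,6-trimethoxy-3-methylphenyl)methylidene]-N-methylmethanaminium chloride (not isolated) | C[N+](C)=Cc1c(OC)c(C)c(OC)cc1OC.[Cl-] | intermediate
3 | 2,4,6-trimethoxy-3-methylbenzaldehyde | O=Cc1c(OC)c(C)c(OC)cc1OC | intermediate
4 | ethyl (E)-3-(2,4,6-trimethoxy-3-methylphenyl)prop-2-enoate | CCOC(=O)/C=C/c1c(OC)c(C)c(OC)cc1OC | intermediate
5 | ethyl 3-(2,4,6-trimethoxy-3-methylphenyl)propanoate | CCOC(=O)CCc1c(OC)c(C)c(OC)cc1OC | intermediate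
6 | ethyl 3-(3-acetyl-2,4,6-trimethoxy-5-methylphenyl)propanoate | CCOC(=O)CCc1c(OC)c(C(C)=O)c(OC)c(C)c1OC | intermediate
7 | ethyl 3-(3-acetyl-2,4-dihydroxy-6-methoxy-5-methylphenyl)propanoate | CCOC(=O)CCc1c(O)c(C(C)=O)c(O)c(C)c1OC | intermediate
8 | ethyl 3-[3-acetyl-2,4-bis(benzyloxy)-6-methoxy-5-methylphenyl]propanoate | CCOC(=O)CCc1c(OCc2ccccc2)c(C(C)=O)c(OCc2ccccc2)c(C)c1OC | intermediate
9 | 3-[3-acetyl-2,4-bis(benzyloxy)-6-methoxy-5-methylphenyl]propanoic acid | OC(=O)CCc1c(OCc2ccccc2)c(C(C)=O)c(OCc2ccccc2)c(C)c1OC | intermediate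
10 | 3-[3-acetyl-2,4-bis(benzyloxy)-6-methoxy-5-methylphenyl]propanoyl chloride | ClC(=O)CCc1c(OCc2ccccc2)c(C(C)=O)c(OCc2ccccc2)c(C)c1OC | intermediate
11 | ethoxyacetylene | CCOC#C | starting material
12 | butanal | CCCC=O | starting material
13 | lithium ethoxyacetylide (not isolated) | [Li]C#COCC | intermediate
14 | racemic 1-ethoxyhex-1-yn-3-ol | CCCC(O)C#COCC | intermediate
15 | racemic tert-butyl[(1-ethoxyhex-1-yn-3-yl)oxy]dimethylsilane | CCCC(O[Si](C)(C)C(C)(C)C)C#COCC | intermediate
16 | 3-[3-acetyl-2,4-bis(benzyloxy)-6-methoxy-5-methylphenyl]prop-1-en-1-one (aldoketene, not isolated) | O=C=CCc1c(OCc2ccccc2)c(C(C)=O)c(OCc2ccccc2)c(C)c1OC | intermediate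
17 | 4-{[3-acetyl-2,4-bis(benzyloxy)-6-methoxy-5-methylphenyl]methyl}-2-[1-(tert-butyldimethylsilyloxy)butyl]-3-ethoxycyclobut-2-en-1-one (diastereomer mixture, each racemic) | CCCC(O[Si](C)(C)C(C)(C)C)C1=C(OCC)C(Cc2c(OCc3ccccc3)c(C(C)=O)c(OCc3ccccc3)c(C)c2OC)C1=O | intermediate
18 | ethyl 4-methylpent-3-enoate | CCOC(=O)CC=C(C)C | starting material
19 | lithium 1,1-dibromo-5-methylhexa-1,4-dien-2-olate (not isolated) | [Li]OC(CC=C(C)C)=C(Br)Br | intermediate
20 | lithium 5-methylhex-4-en-1-yn-1-olate (not isolated) | [Li]OC#CCC=C(C)C | intermediate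
21 | 5-methyl-1-(triisopropylsilyloxy)hex-4-en-1-yne | CC(C)=CCC#CO[Si](C(C)C)(C(C)C)C(C)C | intermediate
22 | (3Z)-5-[3-acetyl-2,4-bis(benzyloxy)-6-methoxy-5-methylphenyl]-2-[1-(tert-butyldimethylsilyloxy)butyl]-3-ethoxypenta-1,3-dien-1-one (vinylketene, racemic, not isolated) | CCCC(O[Si](C)(C)C(C)(C)C)C(=C=O)/C(OCC)=C/Cc1c(OCc2ccccc2)c(C(C)=O)c(OCc2ccccc2)c(C)c1OC | intermediate
23 | 4-{(1Z)-3-[3-acetyl-2,4-bis(benzyloxy)-6-methoxy-5-methylphenyl]-1-ethoxyprop-1-enyl}-4-[1-(tert-butyldimethylsilyloxy)butyl]-2-(3-methylbut-2-enyl)-3-(triisopropylsilyloxy)cyclobut-2-en-1-one (diastereomer mixture, not isolated) | O=C1C(CC=C(C)C)=C(O[Si](C(C)C)(C(C)C)C(C)C)C1(C(CCC)O[Si](C)(C)C(C)(C)C)/C(OCC)=C/Cc1c(OCc2ccccc2)c(C(C)=O)c(OCc2ccccc2)c(C)c1OC | intermediate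
24 | (3E,5Z)-7-[3-acetyl-2,4-bis(benzyloxy)-6-methoxy-5-methylphenyl]-4-[1-(tert-butyldimethylsilyloxy)butyl]-5-ethoxy-2-(3-methylbut-2-enyl)-3-(triisopropylsilyloxy)hepta-1,3,5-trien-1-one (dienylketene, racemic, not isolated) | O=C=C(CC=C(C)C)/C(O[Si](C(C)C)(C(C)C)C(C)C)=C(C(CCC)O[Si](C)(C)C(C)(C)C)\C(OCC)=C\Cc1c(OCc2ccccc2)c(C(C)=O)c(OCc2ccccc2)c(C)c1OC | intermediate
25 | 6-{[3-acetyl-2,4-bis(benzyloxy)-6-methoxy-5-methylphenyl]methyl}-4-[1-(tert-butyldimethylsilyloxy)butyl]-5-ethoxy-2-(3-methylbut-2-enyl)-3-(triisopropylsilyloxy)cyclohexa-2,4-dien-1-one (diastereomer mixture, not isolated) | O=C1C(CC=C(C)C)=C(O[Si](C(C)C)(C(C)C)C(C)C)C(C(CCC)O[Si](C)(C)C(C)(C)C)=C(OCC)C1Cc1c(OCc2ccccc2)c(C(C)=O)c(OCc2ccccc2)c(C)c1OC | intermediate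
26 | racemic 1-[2,6-bis(benzyloxy)-3-({3-[1-(tert-butyldimethylsilyloxy)butyl]-2-ethoxy-6-hydroxy-5-(3-methylbut-2-enyl)-4-(triisopropylsilyloxy)phenyl}methyl)-4-methoxy-5-methylphenyl]ethanone | CCCC(O[Si](C)(C)C(C)(C)C)c1c(OCC)c(Cc2c(OCc3ccccc3)c(C(C)=O)c(OCc3ccccc3)c(C)c2OC)c(O)c(CC=C(C)C)c1O[Si](C(C)C)(C(C)C)C(C)C | intermediate
27 | dicaesium diphenolate of desilylated 26 (racemic, not isolated) | CCCC(O[Si](C)(C)C(C)(C)C)c1c(OCC)c(Cc2c(OCc3ccccc3)c(C(C)=O)c(OCc3ccccc3)c(C)c2OC)c([O-])c(CC=C(C)C)c1[O-].[Cs+].[Cs+] | intermediate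
28 | racemic 1-[2,6-bis(benzyloxy)-3-({2,4-bis(benzyloxy)-5-[1-(tert-butyldimethylsilyloxy)butyl]-6-ethoxy-3-(3-methylbut-2-enyl)phenyl}methyl)-4-methoxy-5-methylphenyl]ethanone | CCCC(O[Si](C)(C)C(C)(C)C)c1c(OCC)c(Cc2c(OCc3ccccc3)c(C(C)=O)c(OCc3ccccc3)c(C)c2OC)c(OCc2ccccc2)c(CC=C(C)C)c1OCc1ccccc1 | intermediate
29 | racemic 1-[2,6-bis(benzyloxy)-3-({2,4-bis(benzyloxy)-6-ethoxy-5-(1-hydroxybutyl)-3-(3-methylbut-2-enyl)phenyl}methyl)-4-methoxy-5-methylphenyl]ethanone | CCCC(O)c1c(OCC)c(Cc2c(OCc3ccccc3)c(C(C)=O)c(OCc3ccccc3)c(C)c2OC)c(OCc2ccccc2)c(CC=C(C)C)c1OCc1ccccc1 | intermediate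
30 | 1-[5-{[3-acetyl-2,4-bis(benzyloxy)-6-methoxy-5-methylphenyl]methyl}-2,4-bis(benzyloxy)-6-ethoxy-3-(3-methylbut-2-enyl)phenyl]butan-1-one | CCCC(=O)c1c(OCC)c(Cc2c(OCc3ccccc3)c(C(C)=O)c(OCc3ccccc3)c(C)c2OC)c(OCc2ccccc2)c(CC=C(C)C)c1OCc1ccccc1 | intermediate
31 | 1-[3-[(3-acetyl-2,4-dihydroxy-6-methoxy-5-methylphenyl)methyl]-2,4,6-trihydroxy-5-(3-methylbut-2-enyl)phenyl]butan-1-one | CCCC(=O)c1c(O)c(CC=C(C)C)c(O)c(Cc2c(O)c(C(C)=O)c(O)c(C)c2OC)c1O | target

**Step count and risks**

Total steps: 17. Longest linear sequence: 14 (steps 1–8, 11, 13–17).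

Steps most likely to fail:

1. Step 13. The donor-stabilised 3-ethoxycyclobutenone may open only slowly, and the [2+2] addition at the fully substituted ketene carbon is crowded, so that vinylketene side reactions or thermal loss of the siloxyalkyne could outpace ring A formation. The fallback uses known chemistry, the methylene bridging of two acylphloroglucinol halves through a phenolic Mannich base; it sets out from 1 and comes back at 31.
   - Acetylation of 1 (AcOH, (CF3CO)2O) gives 1-(2,4,6-trimethoxy-3-methylphenyl)ethanone F1.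
   - BCl3 cleaves the two methoxy groups flanking the acetyl group to give 1-(2,6-dihydroxy-4-methoxy-3-methylphenyl)ethanone F2.
   - A Mannich reaction (aq. CH2O, Me2NH, EtOH) at the one free ring carbon gives 1-{3-[(dimethylamino)methyl]-2,6-dihydroxy-4-methoxy-5-methylphenyl}ethanone F3.
   - Separately, Friedel–Crafts acylation of phloroglucinol with butanoyl chloride (AlCl3) gives 1-(2,4,6-trihydroxyphenyl)butan-1-one F4, and C-prenylation (prenyl bromide, aq. KOH, 0 °C) gives 1-[2,4,6-trihydroxy-3-(3-methylbut-2-enyl)phenyl]butan-1-one F5.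
   - Heating F3 with F5 (dioxane, 90 °C) expels dimethylamine to form 2-acetyl-3-hydroxy-5-methoxy-4-methyl-6-methylidenecyclohexa-2,4-dien-1-one F6, which alkylates the free ring carbon of F5 to give 31.

2. Step 17. Cationic attack on the prenyl double bond under the Lewis acid (addition of HCl, or ring closure of a flanking phenol oxygen onto the tertiary cation) may compete with cleavage of the ethyl ether, the slowest of the five ethers. The fallback carries a robust allyl group through the Lewis acid step and makes the prenyl group last by cross-metathesis; it sets out from 17 and comes back at 31.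
   - Pent-1-en-4-yne is deprotonated (n-BuLi, THF, −78 °C) to lithium pent-4-en-1-yn-1-ide F7, oxidised with LiOOt-Bu to lithium pent-4-en-1-yn-1-olate F8 and silylated (TIPSOTf) to 1-(triisopropylsilyloxy)pent-4-en-1-yne F9.
   - Heating 17 with F9 as in step 13 should pass from vinylketene 22 through the allyl 4-alkenylcyclobutenone F10, the allyl dienylketene F11 and the allyl cyclohexadienone F12 to the allyl phenol F13.
   - The operations of steps 14 to 17 then lead through the allyl caesium diphenolate F14, the allyl tetrabenzyl silyl ether F15, the allyl carbinol F16 and the allyl ketone F17 to the allyl analogue of the target F18.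
   - Cross-metathesis of F18 with 2-methylbut-2-ene (second-generation Grubbs catalyst, CH2Cl2, 40 °C) gives 31.

3. Step 12. LiCHBr2 or LiTMP may deprotonate the doubly activated C2–H of the β,γ-unsaturated ester instead of adding to the ester carbonyl, returning ester (partly as the conjugated isomer) on work-up. The fallback makes the ynolate by oxidation of an acetylide; it sets out from 18 and comes back at 20.
   - Reduction (i-Bu2AlH, CH2Cl2, −78 °C) gives 4-methylpent-3-enal F19.
   - Corey–Fuchs olefination (CBr4, PPh3, CH2Cl2, 0 °C) gives 1,1-dibromo-5-methylhexa-1,4-diene F20.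
   - n-BuLi (2 equiv, THF, −78 °C) gives lithium 5-methylhex-4-en-1-yn-1-ide F21.
   - LiOOt-Bu (−78 → 0 °C) oxidises the acetylide to ynolate 20, which is silylated as in step 12.

**Further compounds**

F1 | step 13 | 1-(2,4,6-trimethoxy-3-methylphenyl)ethanone | CC(=O)c1c(OC)cc(OC)c(C)c1OC
F2 | step 13 | 1-(2,6-dihydroxy-4-methoxy-3-methylphenyl)ethanone | CC(=O)c1c(O)cc(OC)c(C)c1O
F3 | step 13 | 1-{3-[(dimethylamino)methyl]-2,6-dihydroxy-4-methoxy-5-methylphenyl}ethanone | CC(=O)c1c(O)c(CN(C)C)c(OC)c(C)c1O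
F4 | step 13 | 1-(2,4,6-trihydroxyphenyl)butan-1-one | CCCC(=O)c1c(O)cc(O)cc1O
F5 | step 13 | 1-[2,4,6-trihydroxy-3-(3-methylbut-2-enyl)phenyl]butan-1-one | CCCC(=O)c1c(O)cc(O)c(CC=C(C)C)c1O
F6 | step 13 | 2-acetyl-3-hydroxy-5-methoxy-4-methyl-6-methylidenecyclohexa-2,4-dien-1-one (not isolated) | CC(=O)C1=C(O)C(C)=C(OC)C(=C)C1=O
F7 | step 17 | lithium pent-4-en-1-yn-1-ide (not isolated) | [Li]C#CCC=C
F8 | step 17 | lithium pent-4-en-1-yn-1-olate (not isolated) | [Li]OC#CCC=C
F9 | step 17 | 1-(triisopropylsilyloxy)pent-4-en-1-yne | C=CCC#CO[Si](C(C)C)(C(C)C)C(C)C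
F10 | step 17 | 4-{(1Z)-3-[3-acetyl-2,4-bis(benzyloxy)-6-methoxy-5-methylphenyl]-1-ethoxyprop-1-enyl}-4-[1-(tert-butyldimethylsilyloxy)butyl]-2-(prop-2-enyl)-3-(triisopropylsilyloxy)cyclobut-2-en-1-one (not isolated) | O=C1C(CC=C)=C(O[Si](C(C)C)(C(C)C)C(C)C)C1(C(CCC)O[Si](C)(C)C(C)(C)C)/C(OCC)=C/Cc1c(OCc2ccccc2)c(C(C)=O)c(OCc2ccccc2)c(C)c1OC
F11 | step 17 | (3E,5Z)-7-[3-acetyl-2,4-bis(benzyloxy)-6-methoxy-5-methylphenyl]-4-[1-(tert-butyldimethylsilyloxy)butyl]-5-ethoxy-2-(prop-2-enyl)-3-(triisopropylsilyloxy)hepta-1,3,5-trien-1-one (not isolated) | O=C=C(CC=C)/C(O[Si](C(C)C)(C(C)C)C(C)C)=C(C(CCC)O[Si](C)(C)C(C)(C)C)\C(OCC)=C\Cc1c(OCc2ccccc2)c(C(C)=O)c(OCc2ccccc2)c(C)c1OC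
F12 | step 17 | 6-{[3-acetyl-2,4-bis(benzyloxy)-6-methoxy-5-methylphenyl]methyl}-4-[1-(tert-butyldimethylsilyloxy)butyl]-5-ethoxy-2-(prop-2-enyl)-3-(triisopropylsilyloxy)cyclohexa-2,4-dien-1-one (not isolated) | O=C1C(CC=C)=C(O[Si](C(C)C)(C(C)C)C(C)C)C(C(CCC)O[Si](C)(C)C(C)(C)C)=C(OCC)C1Cc1c(OCc2ccccc2)c(C(C)=O)c(OCc2ccccc2)c(C)c1OC
F13 | step 17 | racemic 1-[2,6-bis(benzyloxy)-3-({3-[1-(tert-butyldimethylsilyloxy)butyl]-2-ethoxy-6-hydroxy-5-(prop-2-enyl)-4-(triisopropylsilyloxy)phenyl}methyl)-4-methoxy-5-methylphenyl]ethanone | CCCC(O[Si](C)(C)C(C)(C)C)c1c(OCC)c(Cc2c(OCc3ccccc3)c(C(C)=O)c(OCc3ccccc3)c(C)c2OC)c(O)c(CC=C)c1O[Si](C(C)C)(C(C)C)C(C)C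
F14 | step 17 | dicaesium diphenolate of desilylated F13 (not isolated) | CCCC(O[Si](C)(C)C(C)(C)C)c1c(OCC)c(Cc2c(OCc3ccccc3)c(C(C)=O)c(OCc3ccccc3)c(C)c2OC)c([O-])c(CC=C)c1[O-].[Cs+].[Cs+]
F15 | step 17 | racemic 1-[2,6-bis(benzyloxy)-3-({2,4-bis(benzyloxy)-5-[1-(tert-butyldimethylsilyloxy)butyl]-6-ethoxy-3-(prop-2-enyl)phenyl}methyl)-4-methoxy-5-methylphenyl]ethanone | CCCC(O[Si](C)(C)C(C)(C)C)c1c(OCC)c(Cc2c(OCc3ccccc3)c(C(C)=O)c(OCc3ccccc3)c(C)c2OC)c(OCc2ccccc2)c(CC=C)c1OCc1ccccc1
F16 | step 17 | racemic 1-[2,6-bis(benzyloxy)-3-({2,4-bis(benzyloxy)-6-ethoxy-5-(1-hydroxybutyl)-3-(prop-2-enyl)phenyl}methyl)-4-methoxy-5-methylphenyl]ethanone | CCCC(O)c1c(OCC)c(Cc2c(OCc3ccccc3)c(C(C)=O)c(OCc3ccccc3)c(C)c2OC)c(OCc2ccccc2)c(CC=C)c1OCc1ccccc1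
F17 | step 17 | 1-[5-{[3-acetyl-2,4-bis(benzyloxy)-6-methoxy-5-methylphenyl]methyl}-2,4-bis(benzyloxy)-6-ethoxy-3-(prop-2-enyl)phenyl]butan-1-one | CCCC(=O)c1c(OCC)c(Cc2c(OCc3ccccc3)c(C(C)=O)c(OCc3ccccc3)c(C)c2OC)c(OCc2ccccc2)c(CC=C)c1OCc1ccccc1
F18 | step 17 | 1-[3-[(3-acetyl-2,4-dihydroxy-6-methoxy-5-methylphenyl)methyl]-2,4,6-trihydroxy-5-(prop-2-enyl)phenyl]butan-1-one | CCCC(=O)c1c(O)c(CC=C)c(O)c(Cc2c(O)c(C(C)=O)c(O)c(C)c2OC)c1O
F19 | step 12 | 4-methylpent-3-enal | CC(C)=CCC=O
F20 | step 12 | 1,1-dibromo-5-methylhexa-1,4-diene | CC(C)=CCC=C(Br)Br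
F21 | step 12 | lithium 5-methylhex-4-en-1-yn-1-ide (not isolated) | [Li]C#CCC=C(C)C
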